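**Strategy.** The route rests on cutting the two bonds that tie the pyranone C=C to the carbocycle: C3–C1′ and C8–C2′ (core numbered as a 6-oxabicyclo[3.2.1]octane; C1′–C5′ are the ynone carbons). C3, the only enolizable carbon, and the C8 bridge ketone are 1,4-related across the cyclohexanedione ring that the O6–C7 bridge already spans, and they face each other in its boat. In one operation the C3 potassium enolate adds to the terminus of an ethynyl ketone and the allenolate closes onto C8, forming the bicyclo[2.2.2]octenol, two C–C bonds and both new stereocentres. The precursors are (1R,5R)-2,2,3,5-tetramethyl-6-oxabicyclo[3.2.1]octane-4,8-dione and the silyl ether of (S)-5-hydroxy-5-phenylpent-1-yn-3-one.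

Key step: step 10

Remark: the C3 configuration of the tetramethyl dione is erased on enolization, so the exo-methyl epimer expected from step 6 is used as such; the C3 methyl is introduced only after the ether bridge is in place, because C3 is then the sole enolizable position.
Remark: pre-formed enolates and other species consumed in the same flask are numbered as intermediates; alkoxide salt forms of products before work-up and catalyst-bound species are not.

**Step 1**
Reactants: 1 dimedone (5,5-dimethylcyclohexane-1,3-dione)
Product: 2 2,5,5-trimethylcyclohexane-1,3-dione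
Conditions: MeI (1.1 equiv), K2CO3, acetone, reflux
Reagents that add atoms: iodomethane, CI
Why: C-alkylation (SN2) of the stabilized 1,3-dione enolate at C2, the standard preparation of 2-alkyl-1,3-diones; no stereocentre is formed.

**Step 2**
Reactants: 2 2,5,5-trimethylcyclohexane-1,3-dione
Product: 3 3-(2-methylpropoxy)-2,5,5-trimethylcyclohex-2-en-1-one
Conditions: iBuOH, TsOH·H2O (cat.), toluene, reflux, Dean–Stark
Reagents that add atoms: 2-methylpropan-1-ol, CC(C)CO
Why: Acid-catalysed enol etherification with azeotropic removal of water; the dione is symmetric, so a single vinylogous ester should form.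

**Step 3**
Reactants: 3 3-(2-methylpropoxy)-2,5,5-trimethylcyclohex-2-en-1-one
Product: 6 rac-4-(hydroxymethyl)-2,5,5-trimethylcyclohexane-1,3-dione, via lithium dienolate 4 (not isolated), via hydroxymethyl enol ether 5 (not isolated)
Conditions: LiN(iPr)2 (2.2 equiv), THF, −78 °C; 1H-benzotriazol-1-ylmethanol (1.1 equiv), −78 → −20 °C; then 2 M HCl, THF, 23 °C
Reagents that add atoms: 1H-benzotriazol-1-ylmethanol (anhydrous formaldehyde source), OCn1nnc2ccccc12; water, O
Why: Stork–Danheiser kinetic α′-deprotonation gives the cross-conjugated enolate at the only CH2 next to the ketone, which undergoes an aldol addition to formaldehyde released in the flask by the second equivalent of amide; acid hydrolysis of the enol ether then unveils the dione, whose new stereocentre is racemic.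

**Step 4**
Reactants: 6 rac-4-(hydroxymethyl)-2,5,5-trimethylcyclohexane-1,3-dione
Product: 8 rac-(1R,5R)-2,2,5-trimethyl-6-oxabicyclo[3.2.1]octane-4,8-dione, via 2-iodo dione 7 (not isolated)
Conditions: PhI(OAc)2 (1.2 equiv), Bu4NI (20 mol %), MeCN, 23 °C, dark
Reagents that add atoms: none
Why: Oxidative α-etherification of a 2-alkyl-1,3-dione with a tethered hydroxyl, a known iodide/PhI(OAc)2 cyclization type: acetyl hypoiodite made in the flask iodinates the enol at C2 and the axial hydroxymethyl group displaces iodide in a 5-exo-tet closure, so the bridge can only form cis, while reversible iodination funnels both C2 epimers into the product.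

**Step 5**
Reactants: 8 rac-(1R,5R)-2,2,5-trimethyl-6-oxabicyclo[3.2.1]octane-4,8-dione
Product: 9 (1R,5R)-2,2,5-trimethyl-6-oxabicyclo[3.2.1]octane-4,8-dione
Conditions: preparative chiral SFC, amylose tris(3,5-dimethylphenylcarbamate) phase, CO2/MeOH, 35 °C
Reagents that add atoms: none
Why: Chromatographic resolution of a rigid, neutral diketone on a polysaccharide chiral phase; the bridgeheads C1 and C5 cannot epimerize afterwards, and the (1R,5R) antipode would be assigned by X-ray analysis of a heavy-atom hydrazone derivative or by comparing measured and computed circular dichroism.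

**Step 6**
Reactants: 9 (1R,5R)-2,2,5-trimethyl-6-oxabicyclo[3.2.1]octane-4,8-dione
Product: 11 (1R,3S,5R)-2,2,3,5-tetramethyl-6-oxabicyclo[3.2.1]octane-4,8-dione, via lithium enolate 10 (not isolated)
Conditions: LiN(SiMe3)2 (1.05 equiv), THF, −78 °C; MeI (1.5 equiv), −78 → 0 °C
Reagents that add atoms: iodomethane, CI
Why: Regiospecific enolate alkylation, since C3 is the only enolizable carbon (a C1 enolate would violate Bredt's rule and C5 is quaternary); iodomethane should enter on the exo face anti to the O6–C7 bridge to give the 3-exo-methyl epimer.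

**Step 7**
Reactants: 12 ethyl (S)-3-hydroxy-3-phenylpropanoate
Product: 13 (S)-3-hydroxy-N-methoxy-N-methyl-3-phenylpropanamide
Conditions: MeNH(OMe)·HCl (1.6 equiv), iPrMgCl (4 equiv), THF, −20 → 0 °C
Reagents that add atoms: N,O-dimethylhydroxylamine hydrochloride, CNOC.Cl
Why: Weinreb amide formation by aminolysis of the ester with the chloromagnesium amide; the carbinol is carried as its magnesium alkoxide, which cannot undergo β-elimination, and the stereocentre is not touched.

**Step 8**
Reactants: 13 (S)-3-hydroxy-N-methoxy-N-methyl-3-phenylpropanamide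
Product: 14 (S)-3-[(tert-butyldimethylsilyl)oxy]-N-methoxy-N-methyl-3-phenylpropanamide
Conditions: TBSCl, imidazole, DMF, 23 °C
Reagents that add atoms: tert-butyldimethylsilyl chloride, CC(C)(C)[Si](C)(C)Cl
Why: Standard imidazole-mediated silylation of a secondary alcohol; protection is placed after amide formation so that no β-silyloxy ester is exposed to a basic amide.

**Step 9**
Reactants: 14 (S)-3-[(tert-butyldimethylsilyl)oxy]-N-methoxy-N-methyl-3-phenylpropanamide; 15 ethynylmagnesium bromide
Product: 17 (S)-5-[(tert-butyldimethylsilyl)oxy]-5-phenylpent-1-yn-3-one, via magnesium hemiaminal chelate 16 (not isolated)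
Conditions: HC≡CMgBr (2.5 equiv), THF, 0 °C; inverse quench into cold 1 M HCl
Reagents that add atoms: ethynylmagnesium bromide (15), C#C[Mg]Br
Why: Weinreb ketone synthesis, in which the chelated tetrahedral intermediate prevents over-addition; the cold acidic inverse quench protonates the liberated N,O-dimethylhydroxylamine before it can add to the ynone.

**Step 10**
Reactants: 11 (1R,3S,5R)-2,2,3,5-tetramethyl-6-oxabicyclo[3.2.1]octane-4,8-dione; 17 (S)-5-[(tert-butyldimethylsilyl)oxy]-5-phenylpent-1-yn-3-one
Product: 20 (1R,3S,5S,8R)-8-hydroxy-2,2,3,5-tetramethyl-6-oxabicyclo[3.2.1]octan-4-one bridged from C3 to C8 by C1′H=C2′, with C2′ carrying the (S)-3-[(tert-butyldimethylsilyl)oxy]-3-phenylpropanoyl group, via potassium enolate 18 (not isolated), via allenolate 19 (not isolated)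
Conditions: KN(SiMe3)2 (1.05 equiv), THF, −78 → 0 °C, then −78 °C; 17 (1.2 equiv), THF, −78 → −40 °C; AcOH, −78 °C
Reagents that add atoms: none
Why: KN(SiMe3)2 removes the only enolizable hydrogen (C3–H) to give enolate 18, whose C3 adds to the unhindered alkyne terminus C1′ of 17 to give allenolate 19, and the in-plane carbanion at C2′ then adds to the C8 ketone held 1,4 across the ring in its boat. The sequence is an anionic Michael–aldol bicycloannulation, the ynone counterpart of the aldol closure of 4-acylcyclohexanones to bicyclo[2.2.2]octanols and of Michael–aldol annulations of ketone enolates with alkynones. The one ring formed, the cyclohexene C3–C1′=C2′–C8–C1–C2 of the bicyclo[2.2.2]octene, closes in a 6-(enolexo)-exo-trig aldol. C3 is set by attack of the ynone on the enolate face anti to the O6–C7 bridge (the exo face, syn to C8), and C8 is set because the tethered carbanion can reach the carbonyl only from the side of the three-carbon bridge, which places the new hydroxyl syn to O6–C7; both follow from the resolved bridgeheads C1 and C5. The step needs C- over O-attack and conjugate addition rather than proton transfer from the ynone (acetylenic hydrogen and C4′–H2), which the terminal alkyne acceptor, the potassium counter-ion and the low temperature favour, and it needs the β-silyloxy ketone to survive, which the cold acetic acid quench should secure.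

**Step 11**
Reactants: 20 silyl-protected bridged bicyclo[2.2.2]octenol enone
Product: 21 the corresponding (S)-3-hydroxy-3-phenylpropanoyl enone (free C5′ hydroxyl, otherwise as 20)
Conditions: HF·pyridine, pyridine, THF, 0 → 23 °C
Reagents that add atoms: none
Why: Fluoride-driven Si–O cleavage under buffered, non-basic conditions, so that retro-aldol cleavage and β-elimination of the benzylic carbinol are avoided; the bridgehead C8 hydroxyl cannot ionize.

**Step 12**
Reactants: 21 β-hydroxy enone
Product: 22 target, (1R,3R,5S,8R) core with the (S)-2-phenyl-2,3-dihydro-4H-pyran-4-one fused at C1′=C2′ (ring oxygen on C1′)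
Conditions: PdCl2(MeCN)2 (10 mol %), CuCl (10 mol %), Na2HPO4 (10 mol %), O2 (1 atm), DME, 50 °C
Reagents that add atoms: none
Why: Wacker-type oxidative heterocyclization of a β-hydroxy enone, in which divalent palladium activates C1′=C2′, the C5′ hydroxyl attacks C1′ in a 6-endo-trig sense, and syn β-hydride elimination of C1′–H (the only β-hydrogen of the C2′-bound palladium enolate) restores the double bond as the dihydropyranone; CuCl and O2 return zerovalent palladium to the divalent state, and the C5′–O bond is never broken.

**Compound list**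

1 | dimedone (5,5-dimethylcyclohexane-1,3-dione) | CC1(C)CC(=O)CC(=O)C1 | starting material
2 | 2,5,5-trimethylcyclohexane-1,3-dione | CC1C(=O)CC(C)(C)CC1=O | intermediate
3 | 3-(2-methylpropoxy)-2,5,5-trimethylcyclohex-2-en-1-one | CC(C)COC1=C(C)C(=O)CC(C)(C)C1 | intermediate
4 | lithium dienolate of 3 (C1 enolate, C1=C6) | CC(C)COC1=C(C)C([O-])=CC(C)(C)C1.[Li+] | intermediate
5 | rac-6-(hydroxymethyl)-3-(2-methylpropoxy)-2,5,5-trimethylcyclohex-2-en-1-one (racemate) | CC(C)COC1=C(C)C(=O)C(CO)C(C)(C)C1 | intermediate
6 | rac-4-(hydroxymethyl)-2,5,5-trimethylcyclohexane-1,3-dione (racemate, C2 enolized) | CC1C(=O)CC(C)(C)C(CO)C1=O | intermediate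
7 | 4-(hydroxymethyl)-2-iodo-2,5,5-trimethylcyclohexane-1,3-dione (racemate, both C2 epimers) | CC1(I)C(=O)CC(C)(C)C(CO)C1=O | intermediate
8 | rac-(1R,5R)-2,2,5-trimethyl-6-oxabicyclo[3.2.1]octane-4,8-dione (racemate) | CC1(C)CC(=O)C2(C)OCC1C2=O | intermediate
9 | (1R,5R)-2,2,5-trimethyl-6-oxabicyclo[3.2.1]octane-4,8-dione | CC1(C)[C@@H]2CO[C@@](C)(C2=O)C(=O)C1 | intermediate
10 | lithium C3 enolate of 9 | CC1(C)[C@@H]2CO[C@@](C)(C2=O)C([O-])=C1.[Li+] | intermediate
11 | (1R,3S,5R)-2,2,3,5-tetramethyl-6-oxabicyclo[3.2.1]octane-4,8-dione (3-exo-methyl) | CC1(C)[C@@H]2CO[C@@](C)(C2=O)C(=O)[C@H]1C | intermediate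
12 | ethyl (S)-3-hydroxy-3-phenylpropanoate | CCOC(=O)C[C@H](O)c1ccccc1 | starting material
13 | (S)-3-hydroxy-N-methoxy-N-methyl-3-phenylpropanamide | CON(C)C(=O)C[C@H](O)c1ccccc1 | intermediate
14 | (S)-3-[(tert-butyldimethylsilyl)oxy]-N-methoxy-N-methyl-3-phenylpropanamide | CON(C)C(=O)C[C@@H](c1ccccc1)O[Si](C)(C)C(C)(C)C | intermediate
15 | ethynylmagnesium bromide | C#C[Mg]Br | starting material
16 | magnesium hemiaminal chelate from 14 and 15 (new carbinol centre undefined) | CON(C)C(O[Mg]Br)(C#C)C[C@@H](c1ccccc1)O[Si](C)(C)C(C)(C)C | intermediate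
17 | (S)-5-[(tert-butyldimethylsilyl)oxy]-5-phenylpent-1-yn-3-one | C#CC(=O)C[C@@H](c1ccccc1)O[Si](C)(C)C(C)(C)C | intermediate
18 | potassium C3 enolate of 11 | CC1(C)[C@@H]2CO[C@@](C)(C2=O)C([O-])=C1C.[K+] | intermediate
19 | potassium allenolate, Michael adduct of 18 and 17 (C3–C1′ bond formed on the exo face) | CC1(C)[C@@H]2CO[C@@](C)(C2=O)C(=O)[C@@]1(C)C=C=C([O-])C[C@@H](c1ccccc1)O[Si](C)(C)C(C)(C)C.[K+] | intermediate
20 | silyl-protected bridged bicyclo[2.2.2]octenol enone, (1R,3S,5S,8R) core, (S)-C5′ | CC1(C)[C@@H]2CO[C@]3(C)C(=O)[C@@]1(C)C=C(C(=O)C[C@@H](c4ccccc4)O[Si](C)(C)C(C)(C)C)[C@]23O | intermediate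
21 | β-hydroxy enone, (1R,3S,5S,8R) core, (S)-C5′ carbinol | CC1(C)[C@@H]2CO[C@]3(C)C(=O)[C@@]1(C)C=C(C(=O)C[C@H](O)c4ccccc4)[C@]23O | intermediate
22 | CNP0322161.1, caged dihydropyranone, (1R,3R,5S,8R) core, (S)-2-phenyl | CC1(C)[C@@H]2CO[C@]3(C)C(=O)[C@@]1(C)C1=C(C(=O)C[C@@H](c4ccccc4)O1)[C@]23O | target

**Step count.** Total: 12 steps. Longest linear sequence: 9 steps (steps 1–6, then 10–12); the ynone branch (steps 7–9) is 3 steps.

**Steps most likely to fail**

1. Step 10. The hindered, fully substituted enolate carbon may act as a base rather than a nucleophile (proton transfer from the acetylenic or C4′ hydrogens), may react through oxygen, or the sequence may stall after the conjugate addition. The fallback sets out from 11 (with 17) and returns at 20. Compound 11 is converted with KN(SiMe3)2 and Me3SiCl into its trimethylsilyl enol ether F1. A Mukaiyama–Michael addition of F1 to 17 (BF3·OEt2, CH2Cl2, −78 °C) then forms the C3–C1′ bond without any basic species and gives the (E)-enone Michael adduct F2. Me2AlSPh (CH2Cl2, −78 → 0 °C) adds thiolate to C1′ and the aluminium enolate closes onto C8 in a Michael–aldol sequence, giving the β-phenylthio aldol F3. Oxidation with mCPBA gives the sulfone F4, from which DBU removes benzenesulfinate by E1cB elimination to restore C1′=C2′ and deliver 20.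

2. Step 12. Oxypalladation may fail at the hindered, electron-poor trisubstituted alkene, or oxidation of the benzylic carbinol may compete. The fallback sets out from 20 and returns at 22. Copper-catalysed conjugate borylation (B2pin2, CuCl, NaOtBu, DPEphos, MeOH, THF) places boron on C1′ to give the β-boryl ketone F5. NaBO3·4H2O converts it into the β-hydroxy ketone F6, and Dess–Martin periodinane gives the 1,3-diketone F7. Aqueous HF in MeCN removes the silyl group to give the hydroxy diketone F8, and TsOH in CH2Cl2 closes the C5′ hydroxyl onto the C1′ carbonyl and dehydrates the hemiketal to 22; the ring oxygen can only end up on C1′.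

3. Step 4. Iodination at C2 may not be followed by ring closure because substitution at the tertiary, doubly acylated carbon is slow, or oxidation may divert to the carbinol. The fallback sets out from 6 and returns at 8, with the roles of nucleophile and electrophile reversed. Dimethyldioxirane (acetone, 0 °C) hydroxylates the enol at C2 to give 2-hydroxy-4-(hydroxymethyl)-2,5,5-trimethylcyclohexane-1,3-dione, whose cis isomer F9 is the productive one. Under Mitsunobu conditions (PPh3, DIAD, THF) the primary carbinol is activated and the acidic tertiary hydroxyl closes the five-membered ether to 8.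

**Further compounds**

F1 | step 10 | (1R,5R)-2,2,3,5-tetramethyl-4-(trimethylsilyloxy)-6-oxabicyclo[3.2.1]oct-3-en-8-one | CC1(C)[C@@H]2CO[C@@](C)(C2=O)C(O[Si](C)(C)C)=C1C
F2 | step 10 | (E)-enone Michael adduct, C3 of the dione bonded to C1′ on the exo face | CC1(C)[C@@H]2CO[C@@](C)(C2=O)C(=O)[C@@]1(C)/C=C/C(=O)C[C@@H](c1ccccc1)O[Si](C)(C)C(C)(C)C
F3 | step 10 | β-phenylthio aldol, cage closed, C1′ and C2′ configurations undefined | CC1(C)[C@@H]2CO[C@]3(C)C(=O)[C@@]1(C)C(Sc1ccccc1)C(C(=O)C[C@@H](c1ccccc1)O[Si](C)(C)C(C)(C)C)[C@]23O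
F4 | step 10 | β-phenylsulfonyl aldol | CC1(C)[C@@H]2CO[C@]3(C)C(=O)[C@@]1(C)C(S(=O)(=O)c1ccccc1)C(C(=O)C[C@@H](c1ccccc1)O[Si](C)(C)C(C)(C)C)[C@]23O
F5 | step 12 | β-(pinacolatoboryl) ketone from 20, C1′ and C2′ configurations undefined | CC1(C)[C@@H]2CO[C@]3(C)C(=O)[C@@]1(C)C(B4OC(C)(C)C(C)(C)O4)C(C(=O)C[C@@H](c1ccccc1)O[Si](C)(C)C(C)(C)C)[C@]23O
F6 | step 12 | β-hydroxy ketone (C1′ carbinol) | CC1(C)[C@@H]2CO[C@]3(C)C(=O)[C@@]1(C)C(O)C(C(=O)C[C@@H](c1ccccc1)O[Si](C)(C)C(C)(C)C)[C@]23O
F7 | step 12 | 1,3-diketone (C1′ ketone), silyl ether | CC1(C)[C@@H]2CO[C@]3(C)C(=O)[C@@]1(C)C(=O)C(C(=O)C[C@@H](c1ccccc1)O[Si](C)(C)C(C)(C)C)[C@]23O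
F8 | step 12 | δ-hydroxy 1,3-diketone, free (S)-carbinol | CC1(C)[C@@H]2CO[C@]3(C)C(=O)[C@@]1(C)C(=O)C(C(=O)C[C@H](O)c1ccccc1)[C@]23O
F9 | step 4 | cis-2-hydroxy-4-(hydroxymethyl)-2,5,5-trimethylcyclohexane-1,3-dione (racemate, relative configuration shown) | CC1(C)[C@H](CO)C(=O)[C@](C)(O)C(=O)C1
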